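The runs are simulated with constants of no real substance.

6 questions stood, 5 of them an end amount per flask and the last the best flask, so I wanted one number that sorted the flasks.

| setting | Saturday's | Monday's | Friday's | blue | grey | violet | amber | red |
|---|---|---|---|---|---|---|---|---|
| starting material | 14 mM | 7 mM | 28 mM | 14 mM | 14 mM | 14 mM | 14 mM (in portions, 3, over 2.0 min) | 14 mM (fed, over 2.0 min) |
| partner | 2 equiv | 2 equiv | 2 equiv | 2.00 equiv (fed, over 2.0 min) | 2.00 equiv | 2.00 equiv (fed, over 12 s) | 2.00 equiv | 2.00 equiv |
| remark | run made earlier | run made earlier | run made earlier | all else is in the flask from the start; the feed brings no volume worth counting | everything together at the start | all else is in the flask from the start; the feed brings no volume worth counting | first portion at the start, last at 2.0 min | all else is in the flask from the start; the feed brings no volume worth counting |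
| time |  |  |  | 2.5 min | 2.5 min | 2.5 min | 2.5 min | 2.5 min |

- Saturday's (time / min: bis adduct / %, starting material / %): 0.200: 9.3, 0.5; 0.333: 13.0, 0.9; 0.500: 14.6, 0; 0.833: 16.5, 0; 1.50: 14.3, 0.3; 2.50: 14.3, 0.5
- Monday's (time / s: bis adduct / %, starting material / %): 15.0: 5.7, 6.3; 30.0: 8.4, 1.2; 50.0: 11.8, 0.6; 60.0: 9.4, 1.5; 80.0: 12.2, 1.4; 90.0: 13.7, 0.7
- Friday's (time / s: bis adduct / %, starting material / %): 15.0: 15.4, 0; 30.0: 17.0, 0; 50.0: 15.8, 0; 60.0: 16.6, 1.6; 80.0: 18.1, 0; 90.0: 15.7, 0

(readings scatter by 1 percentage point)

- the best flask by amount of bis adduct, in percent of the starting material charged; "all alike" if 1.5 percentage points covers them all (blue / grey / violet / amber / red / all alike)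
- amount of bis adduct at the end, in percent of the starting material charged, blue
- amount of bis adduct at the end, in percent of the starting material charged, grey
- amount of bis adduct at the end, in percent of the starting material charged, violet
- amount of bis adduct at the end, in percent of the starting material charged, amber
- amount of bis adduct at the end, in percent of the starting material charged, red



I took the settings in turn, starting with concentration. If the steps are bimolecular, doubling c(starting material) should halve the time to the plateau and leave its height alone. Saturday's bis adduct reached its plateau at about 0.500 min, as a reading, and from there it averaged 14.9 %. Friday's run, at twice the concentration, was already level at its first reading, 15.0 s, which is half of Saturday's time, and it averaged 16.4 %. The height therefore moved by 1.5 percentage points, against a scatter of 1 point per reading.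

Next came time. Grey ran for 5.00 plateau times, so I expected it to sit at the plateau, near 14.9 %.

Then came the length of the feed:

feed number = feed time / plateau time
blue and red: 2.0 min / 0.500 min = 4.00
violet: 12 s / 0.500 min = 0.400

This feed number, the feed time over the plateau time, is a Damköhler number of the dosing. Violet's feed ended before the plateau time, so I reckoned violet would stay close to grey. Blue's feed outlasted the plateau time, so I no longer reckoned blue as a batch flask, and I put it below grey by more than 1.5 points.

Last came what is fed. Red has the same feed number as blue, and amber's portions stand 1.00 min apart, which is 2.00 plateau times, so I placed both low as well, and grey first.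

The forecast named blue as best, with 20 % there, 15 % in grey, 15.5 % in violet, 12 % in amber and 11 % in red, on the ground that “Slow partner feed keeps partner low and disfavours second-order self-loss”; I differed from it on blue.

Grey was the best flask at 15.5 %, and amber gave 6.45 %. At 2.50 min, blue held 64.7 % side product, which counts as two, against 16.6 % in grey.

    partner + mono adduct → bis adduct (k = 1.10 M⁻¹ s⁻¹)
    partner + bis adduct → triple product (k = 3.10 M⁻¹ s⁻¹)
    partner → decomposed reagent (k = 0.0230 s⁻¹)
    starting material + mono adduct → side product (k = 6.00 M⁻¹ s⁻¹)
    partner + triple product → tetra adduct (k = 40.0 M⁻¹ s⁻¹)
    starting material + partner → mono adduct (k = 23.0 M⁻¹ s⁻¹)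

At feed number 0.400, violet gave 14.0 %, which is 1.5 points below grey. At feed number 4.00, blue gave 7.06 %, which is 8.4 points below grey. Red, at the same feed number 4.00 but fed with starting material, gave 5.68 %.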